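The 2,8-dioxabicyclo[3.2.1]octane is read as a carbonyl ylide cycloadduct (chain numbering: amide carbonyl C1 to ketal methyl C17). The bridging oxygen O13 and its two bridgeheads (ketal carbon C16, carbinol carbon C13), shared by the 1,3-dioxane and tetrahydrofuran rings, are the dipole. The C14–C15 bridge is the dipolarophile. The precursor is an acyclic α'-acetoxy diazoketone. With Rh(II), the acetate carbonyl oxygen attacks the carbenoid carbon (O13–C13, dioxane ring). The ylide then adds to phenyl vinyl sulfone, an ethylene equivalent (C15–C16 and C13–C14, tetrahydrofuran ring), setting C13 and C16 from C11 in one operation. Crotylboration, propargylation and Stille coupling to a cyclobutenone-derived naphthoquinone finish the target.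

Key step: step 6

Remark: O11 and O13 are the two ketal oxygens; positions of the naphthoquinone are given as "ring position n".
Remark (assumption): 12–14 are drawn as the C15-exo-sulfonyl isomer expected from the ylide polarisation. Other regio- or exo/endo isomers would carry the same C11, C13 and C16 configuration and lose the difference in step 9.

Step 1
Reactants: 1 (S)-4-benzyl-3-propionyloxazolidin-2-one; 2 acrolein
Product: 4 (S)-4-benzyl-3-[(2S,3R)-3-hydroxy-2-methylpent-4-enoyl]oxazolidin-2-one, via dibutylboron (Z)-enolate 3 (not isolated)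
Conditions: n-Bu2BOTf, Et3N, CH2Cl2, −78 → 0 °C; 2, −78 → 0 °C; then pH 7 buffer, MeOH, 30 % H2O2, 0 °C
Reagents that add atoms: dibutylboron triflate CCCCB(CCCC)OS(=O)(=O)C(F)(F)F (boron and butyl groups of 3 only)
Why: Evans syn aldol: the (Z)-boron enolate reacts through a chair Zimmerman–Traxler transition state on the face away from the benzyl group, which sets C10 and C11 (10,11-syn) in the required absolute sense.

Step 2
Reactants: 4 syn-aldol imide
Product: 5 (2R,3R)-2-methylpent-4-ene-1,3-diol
Conditions: LiBH4, MeOH (1 equiv), Et2O, 0 °C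
Reagents that add atoms: none
Why: Reductive cleavage of the imide by borohydride frees the C9 carbinol and returns the auxiliary without touching C10, C11 or the vinyl group.

Step 3
Reactants: 5 (2R,3R)-2-methylpent-4-ene-1,3-diol
Product: 6 (2R,3R)-2-methylpent-4-ene-1,3-diyl diacetate
Conditions: Ac2O, pyridine, DMAP (cat.), CH2Cl2, 0 °C → rt
Reagents that add atoms: acetic anhydride CC(=O)OC(C)=O
Why: DMAP-catalysed acetylation; the C11 acetate is the future C16/C17/O13 unit and the C9 acetate is an electron-withdrawing protecting group.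

Step 4
Reactants: 6 diacetate
Product: 7 (2S,3R)-2,4-diacetoxy-3-methylbutanoic acid
Conditions: RuCl3·xH2O (2 mol %), NaIO4 (4.1 equiv), EtOAc–MeCN–H2O, rt
Reagents that add atoms: sodium periodate [Na+].[O-]I(=O)(=O)=O; water O
Why: RuO4-catalysed oxidative cleavage converts the terminal vinyl group into the C12 carboxylic acid, and the acetates and stereocentres are inert to it.

Step 5
Reactants: 7 (2S,3R)-2,4-diacetoxy-3-methylbutanoic acid
Product: 9 (2R,3S)-5-diazo-2-methyl-4-oxopentane-1,3-diyl diacetate, via acid chloride 8 (not isolated)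
Conditions: (COCl)2, DMF (cat.), CH2Cl2, 0 °C → rt, concentrate; CH2N2 (3 equiv), Et2O, 0 °C
Reagents that add atoms: oxalyl chloride O=C(Cl)C(=O)Cl (chlorine of 8 only); diazomethane C=[N+]=[N-]
Why: Arndt–Eistert-type acylation of diazomethane gives the terminal α-diazoketone (C13), and excess CH2N2 scavenges HCl so that the α-acetoxy centre C11 is not epimerised.

Step 6
Reactants: 9 α'-acetoxy diazoketone; 10 phenyl vinyl sulfone
Product: 12 keto sulfone cycloadduct (R)-2-[1-methyl-4-oxo-7-exo-(phenylsulfonyl)-2,8-dioxabicyclo[3.2.1]octan-3-yl]propyl acetate, via cyclic carbonyl ylide 11 (not isolated)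
Conditions: Rh2(OAc)4 (2 mol %), 10 (5 equiv), PhCF3, 80 °C, slow addition of 9
Reagents that add atoms: none
Why: Rh2(OAc)4 expels N2 from 9 and the electrophilic carbenoid carbon C13 is attacked by the carbonyl oxygen of the neighbouring C11 acetate, which forms O13–C13 and closes the 1,3-dioxane ring as the six-membered cyclic ylide 11 (ring closure by O-attack on the carbenoid, the ylide being stabilised as the C12 enolate); 11 then adds suprafacially to phenyl vinyl sulfone in a [π4s+π2s] 1,3-dipolar cycloaddition that forms C13–C14 and C15–C16 and so closes the tetrahydrofuran ring and the complete 2,8-dioxabicyclo[3.2.1]octane. The closest known reaction type is the tandem Rh(II) carbonyl ylide formation/1,3-dipolar cycloaddition of ester-tethered diazocarbonyl compounds, which is established for this ring system. C13 and C16 are set together because both C–C bonds must form on one face of the nearly planar ylide, and that face is chosen by the resident C11 stereocentre: the dipolarophile should approach anti to the branched C10 substituent, which thereby becomes equatorial as in the target. Regiochemistry follows the ylide polarisation (enolate-like C13 to the β-CH2 of the sulfone, dioxocarbenium-like C16 to the α-carbon) and, like the configuration at the sulfonyl carbon C15, is erased in step 9. The step needs chemoselectivity for ylide formation and trapping over C–H insertion, 1,4-H shift, cyclopropanation and carbene dimerisation: the only 1,5-C–H bonds are a primary methyl C–H and a CH2 deactivated by its acetoxy group, the second acetate could only give an eight-membered ylide, the electron-poor alkene is not cyclopropanated, and slow addition into excess dipolarophile intercepts 11 as it forms.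

Step 7
Reactants: 12 keto sulfone cycloadduct
Product: 13 (R)-2-[1-methyl-4-methylene-7-exo-(phenylsulfonyl)-2,8-dioxabicyclo[3.2.1]octan-3-yl]propyl acetate
Conditions: Ph3PCH3Br (1.5 equiv), KHMDS (1.4 equiv), THF, 0 °C; then 12, 0 °C → rt
Reagents that add atoms: methyltriphenylphosphonium bromide C[P+](c1ccccc1)(c1ccccc1)c1ccccc1.[Br-]
Why: Wittig methylenation of the C12 ketone, which cannot enolise toward the bridgehead and whose C11 epimerisation would only return the favoured equatorial isomer, while the slight deficit of base avoids deprotonation next to the sulfone.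

Step 8
Reactants: 13 exocyclic alkene
Product: 14 (R)-2-[1,4-dimethyl-7-exo-(phenylsulfonyl)-2,8-dioxabicyclo[3.2.1]octan-3-yl]propyl acetate with equatorial C12 methyl
Conditions: H2 (1 atm), 10 % Pd/C, EtOAc, rt
Reagents that add atoms: none
Why: Heterogeneous hydrogenation should deliver H2 to the open face of the alkene, anti to the C14–C15 bridge and flanked only by the ring oxygens, so that the C12 methyl becomes equatorial (11,12-anti and 12,13-syn as in the target).

Step 9
Reactants: 14 saturated sulfone acetate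
Product: 15 (R)-2-[(1S,3S,4R,5S)-1,4-dimethyl-2,8-dioxabicyclo[3.2.1]octan-3-yl]propan-1-ol
Conditions: Mg turnings (excess), MeOH, rt → 40 °C; sat. aq NH4Cl; then PPTS (cat.), CH2Cl2, rt
Reagents that add atoms: none
Why: Reductive desulfonylation by electron transfer from Mg in MeOH removes the sulfonyl group while Mg(OMe)2 transesterifies the C9 acetate, and any hydroxy enol ether formed by β-elimination toward C16 re-closes to the same thermodynamic ketal on the PPTS treatment.

Step 10
Reactants: 15 ketal alcohol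
Product: 16 C9 aldehyde 2-(1,4-dimethyl-2,8-dioxabicyclo[3.2.1]octan-3-yl)propanal with C10–C13 and C16 unchanged
Conditions: Dess–Martin periodinane, CH2Cl2, 0 °C → rt
Reagents that add atoms: none
Why: Dess–Martin oxidation gives the α-branched aldehyde under mild non-basic conditions that do not epimerise C10.

Step 11
Reactants: 16 C9 aldehyde; 17 (E)-but-2-ene
Product: 19 (8R,9R,10R) homoallylic alcohol C7–C17 with terminal vinyl group, via (E)-crotyldiisopinocampheylborane 18 (not isolated)
Conditions: 17, KOt-Bu, n-BuLi, THF, −78 → −45 °C; (+)-Ipc2BOMe, −78 °C; BF3·OEt2; 16, −78 °C; then 3 M NaOH, 30 % H2O2, rt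
Reagents that add atoms: (+)-B-methoxydiisopinocampheylborane COB([C@H]1C[C@H]2C[C@@H]([C@@H]1C)C2(C)C)[C@H]1C[C@H]2C[C@@H]([C@@H]1C)C2(C)C (boron and Ipc groups of 18 only)
Why: Brown asymmetric (E)-crotylboration: the chair transition state gives the 8,9-anti relationship and the Ipc ligands derived from (−)-α-pinene direct attack to the Re face of 16, overriding the small Felkin bias to give the 9,10-anti triad.

Step 12
Reactants: 19 homoallylic alcohol
Product: 20 C9 triethylsilyl ether of 19
Conditions: TESCl, imidazole, CH2Cl2, 0 °C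
Reagents that add atoms: chlorotriethylsilane CC[Si](Cl)(CC)CC
Why: Silyl ether formation masks the C9 hydroxyl so that the β-oxygenated aldehyde of step 13 cannot chelate or eliminate, and the group falls in the final acid step.

Step 13
Reactants: 20 TES ether
Product: 21 C7 aldehyde with C8–C13 and C16 unchanged
Conditions: O3, CH2Cl2, −78 °C; then PPh3, −78 °C → rt
Reagents that add atoms: ozone [O-][O+]=O
Why: Ozonolysis with reductive work-up cleaves the only alkene to the C7 aldehyde, and the ketal carbon carries no hydrogen and is inert to ozone.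

Step 14
Reactants: 22 (R)-but-3-yn-2-ol
Product: 23 (R)-but-3-yn-2-yl methanesulfonate
Conditions: MsCl, Et3N, CH2Cl2, −78 °C
Reagents that add atoms: methanesulfonyl chloride CS(=O)(=O)Cl
Why: O-sulfonylation (mesylate formation) proceeds with retention at the carbinol carbon.

Step 15
Reactants: 21 C7 aldehyde; 23 (R)-but-3-yn-2-yl methanesulfonate
Product: 25 (6S,7S) homopropargylic alcohol C4–C17 with terminal alkyne, via allenylindium reagent 24 (not isolated)
Conditions: PdCl2(dppf) (5 mol %), InI (1.4 equiv), THF–HMPA (3:1), rt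
Reagents that add atoms: indium(I) iodide [In]I (indium and iodine of 24 only)
Why: Marshall propargylation: anti SN2' oxidative addition of Pd(0) and transmetalation give the axially chiral allenylindium 24, which adds through a cyclic SE2' transition state to set C6 from the mesylate and the 6,7-anti relationship, with attack on the Felkin face of 21 (7,8-syn).

Step 16
Reactants: 25 terminal alkyne
Product: 26 (E)-vinylstannane C4–C17
Conditions: n-Bu3SnH, PdCl2(PPh3)2 (3 mol %), THF, 0 °C
Reagents that add atoms: tributyltin hydride CCCC[SnH](CCCC)CCCC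
Why: Pd-catalysed syn hydrostannation places tin at the unhindered terminus because of the branched propargylic carbon C6 and fixes the (E) geometry of C4=C5.

Step 17
Reactants: 27 propargyl alcohol
Product: 29 (Z)-3-iodo-2-methylprop-2-en-1-ol, via chelated vinylmagnesium alkoxide 28 (not isolated)
Conditions: MeMgBr (2.5 equiv), CuI (10 mol %), Et2O, −20 °C → rt; then I2, 0 °C
Reagents that add atoms: methylmagnesium bromide C[Mg]Br; iodine II
Why: Cu-catalysed hydroxyl-directed anti carbomagnesiation gives the five-membered chelated vinylmagnesium species, whose iodinolysis with retention places iodine cis to CH2OH, the future (2Z) geometry.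

Step 18
Reactants: 29 (Z)-3-iodo-2-methylprop-2-en-1-ol
Product: 30 (Z)-3-iodo-2-methylacrylic acid
Conditions: TEMPO (20 mol %), PhI(OAc)2 (2.2 equiv), MeCN–H2O (1:1), rt
Reagents that add atoms: water O
Why: TEMPO/PhI(OAc)2 oxidation takes the allylic alcohol through the aldehyde hydrate to the acid under near-neutral conditions that do not isomerise the (Z)-iodoalkene.

Step 19
Reactants: 31 diisopropyl squarate
Product: 33 3-isopropoxycyclobut-3-ene-1,2-dione, via hydroxycyclobutenone 32 (not isolated)
Conditions: LiAlH(Ot-Bu)3, THF, −78 → 0 °C; then 6 M HCl, CH2Cl2, rt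
Reagents that add atoms: none
Why: Selective 1,2-reduction of one squarate carbonyl followed by acid-induced loss of isopropanol gives the semisquarate.

Step 20
Reactants: 34 2,4-dihydroxy-3-methylbenzoic acid
Product: 35 2,4-dihydroxy-5-iodo-3-methylbenzoic acid
Conditions: NIS (1.0 equiv), MeCN, 0 °C → rt, dark
Reagents that add atoms: N-iodosuccinimide O=C1CCC(=O)N1I
Why: Electrophilic aromatic iodination goes to C5, the only free position ortho/para to both hydroxyl groups.

Step 21
Reactants: 35 iodo acid
Product: 36 4-methoxybenzyl 5-iodo-2,4-bis[(4-methoxybenzyl)oxy]-3-methylbenzoate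
Conditions: PMBCl (3.5 equiv), K2CO3, n-Bu4NI (cat.), DMF, 60 °C
Reagents that add atoms: 4-methoxybenzyl chloride COc1ccc(CCl)cc1
Why: Williamson and carboxylate alkylation install three acid-labile PMB groups in a single operation.

Step 22
Reactants: 36 aryl iodide; 33 3-isopropoxycyclobut-3-ene-1,2-dione
Product: 38 racemic 4-aryl-4-hydroxy-3-isopropoxycyclobut-2-en-1-one, via arylmagnesium chloride 37 (not isolated)
Conditions: i-PrMgCl·LiCl, THF, −40 °C; then 33, −78 → −40 °C; sat. aq NH4Cl
Reagents that add atoms: isopropylmagnesium chloride–lithium chloride CC(C)[Mg]Cl.[Li+].[Cl-] (MgCl of 37 only)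
Why: Iodine–magnesium exchange tolerates the ester at low temperature and the aryl Grignard adds 1,2 to the more electrophilic carbonyl of 33, the one outside the vinylogous ester and next to the alkoxy-bearing carbon, giving a racemic carbinol centre that is destroyed in step 23.

Step 23
Reactants: 38 arylhydroxycyclobutenone
Product: 40 PMB-protected 2-isopropoxy-1,4-naphthoquinone, via naphthohydroquinone 39 (not isolated)
Conditions: toluene, 110 °C; then Ag2O, rt
Reagents that add atoms: none
Why: Moore rearrangement: 4π electrocyclic opening with outward rotation of the hydroxyl gives the aryl vinylketene, 6π closure onto the only free ortho carbon and tautomerisation give 39, and Ag2O oxidation gives the quinone with the alkoxy group at ring position 2, next to the carbonyl that is peri to the ring position 8 oxygen.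

Step 24
Reactants: 40 2-isopropoxyquinone
Product: 41 PMB-protected 2-amino-1,4-naphthoquinone
Conditions: NH3 (7 M in MeOH), THF, 0 °C → rt
Reagents that add atoms: ammonia N
Why: Addition–elimination at the vinylogous ester replaces the 2-isopropoxy group by NH2 without change of regiochemistry.

Step 25
Reactants: 41 aminoquinone; 30 (Z)-3-iodo-2-methylacrylic acid
Product: 43 (Z)-3-iodo-2-methylacrylamide of 41, via (Z)-3-iodo-2-methylacryloyl chloride 42 (not isolated)
Conditions: 30, 1-chloro-N,N,2-trimethylprop-1-en-1-amine, CH2Cl2, 0 °C; separately 41, NaH (2.2 equiv), THF, 0 °C; combine, 0 °C → rt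
Reagents that add atoms: 1-chloro-N,N,2-trimethylprop-1-en-1-amine CC(C)=C(Cl)N(C)C (chlorine of 42 only)
Why: N-acylation of the sodium salt of the vinylogous amide by the acid chloride, which is made under neutral conditions with the α-chloroenamine so that the (Z)-iodoalkene is retained.

Step 26
Reactants: 26 (E)-vinylstannane; 43 (Z)-iodoacrylamide
Product: 44 tris-PMB 9-O-TES rifsaliniketal
Conditions: Pd2(dba)3·CHCl3 (5 mol %), AsPh3 (20 mol %), NMP, rt, dark
Reagents that add atoms: none
Why: Stille cross-coupling joins C3 and C4 with retention of both alkene geometries to give the (2Z,4E)-dienamide under neutral conditions that tolerate the quinone, the free hydroxyl and the ketal.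

Step 27
Reactants: 44 protected rifsaliniketal
Product: 45 rifsaliniketal
Conditions: TFA–CH2Cl2 (1:5), anisole (10 equiv), 0 °C; then pH 5 phosphate buffer
Reagents that add atoms: none
Why: Acidolysis (SN1 cleavage with anisole as cation trap) removes the PMB ester and both PMB ethers and cleaves the TES ether, while the bicyclic ketal, being the thermodynamic ketal of the C11/C13 diol and the C16 ketone, should survive reversible ionisation.

Compound list
1 | (S)-4-benzyl-3-propionyloxazolidin-2-one | CCC(=O)N1[C@@H](Cc2ccccc2)COC1=O | starting material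
2 | acrolein | C=CC=O | starting material
3 | dibutylboron (Z)-enolate of 1 | C/C=C(\OB(CCCC)CCCC)N1[C@@H](Cc2ccccc2)COC1=O | intermediate
4 | (S)-4-benzyl-3-[(2S,3R)-3-hydroxy-2-methylpent-4-enoyl]oxazolidin-2-one | O=C([C@@H](C)[C@@H](C=C)O)N1[C@@H](Cc2ccccc2)COC1=O | intermediate
5 | (2R,3R)-2-methylpent-4-ene-1,3-diol | OC[C@@H](C)[C@@H](C=C)O | intermediate
6 | (2R,3R)-2-methylpent-4-ene-1,3-diyl diacetate | CC(=O)OC[C@@H](C)[C@@H](C=C)OC(C)=O | intermediate
7 | (2S,3R)-2,4-diacetoxy-3-methylbutanoic acid | CC(=O)OC[C@@H](C)[C@@H](C(=O)O)OC(C)=O | intermediate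
8 | (2S,3R)-2,4-diacetoxy-3-methylbutanoyl chloride | CC(=O)OC[C@@H](C)[C@@H](C(=O)Cl)OC(C)=O | intermediate
9 | (2R,3S)-5-diazo-2-methyl-4-oxopentane-1,3-diyl diacetate | CC(=O)OC[C@@H](C)[C@@H](C(=O)C=[N+]=[N-])OC(C)=O | intermediate
10 | phenyl vinyl sulfone | C=CS(=O)(=O)c1ccccc1 | starting material
11 | six-membered cyclic carbonyl ylide (O13 oxonium, C13 carbanion, C12 ketone) | CC(=O)OC[C@@H](C)[C@@H]1OC(C)=[O+][CH-]C1=O | intermediate
12 | keto sulfone cycloadduct; C11 side chain equatorial and anti to the C14–C15 bridge, sulfonyl exo at C15 | CC(=O)OC[C@@H](C)[C@@H]1O[C@@]2(C)[C@H](S(=O)(=O)c3ccccc3)C[C@H](O2)C1=O | intermediate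
13 | C12 exocyclic methylene derivative of 12 | CC(=O)OC[C@@H](C)[C@@H]1O[C@@]2(C)[C@H](S(=O)(=O)c3ccccc3)C[C@H](O2)C1=C | intermediate
14 | saturated sulfone acetate with equatorial C12 methyl | CC(=O)OC[C@@H](C)[C@@H]1O[C@@]2(C)[C@H](S(=O)(=O)c3ccccc3)C[C@H](O2)[C@H]1C | intermediate
15 | (R)-2-[(1S,3S,4R,5S)-1,4-dimethyl-2,8-dioxabicyclo[3.2.1]octan-3-yl]propan-1-ol | OC[C@@H](C)[C@@H]1O[C@@]2(C)CC[C@H](O2)[C@H]1C | intermediate
16 | C9 aldehyde derived from 15 | O=C[C@@H](C)[C@@H]1O[C@@]2(C)CC[C@H](O2)[C@H]1C | intermediate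
17 | (E)-but-2-ene | C/C=C/C | starting material
18 | (E)-crotyldiisopinocampheylborane, Ipc from (−)-α-pinene | C/C=C/CB([C@H]1C[C@H]2C[C@@H]([C@@H]1C)C2(C)C)[C@H]1C[C@H]2C[C@@H]([C@@H]1C)C2(C)C | intermediate
19 | (8R,9R,10R) homoallylic alcohol, 8,9-anti and 9,10-anti | C=C[C@@H](C)[C@@H](O)[C@@H](C)[C@@H]1O[C@@]2(C)CC[C@H](O2)[C@H]1C | intermediate
20 | C9 triethylsilyl ether of 19 | C=C[C@@H](C)[C@@H](O[Si](CC)(CC)CC)[C@@H](C)[C@@H]1O[C@@]2(C)CC[C@H](O2)[C@H]1C | intermediate
21 | C7 aldehyde | O=C[C@@H](C)[C@@H](O[Si](CC)(CC)CC)[C@@H](C)[C@@H]1O[C@@]2(C)CC[C@H](O2)[C@H]1C | intermediate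
22 | (R)-but-3-yn-2-ol | C#C[C@@H](C)O | starting material
23 | (R)-but-3-yn-2-yl methanesulfonate | C#C[C@@H](C)OS(C)(=O)=O | intermediate
24 | axially chiral buta-1,2-dienylindium(III) iodide methanesulfonate | [H]C(C)=[C@]=C([H])[In](I)OS(C)(=O)=O | intermediate
25 | (6S,7S) homopropargylic alcohol, 6,7-anti and 7,8-syn | C#C[C@H](C)[C@H](O)[C@@H](C)[C@@H](O[Si](CC)(CC)CC)[C@@H](C)[C@@H]1O[C@@]2(C)CC[C@H](O2)[C@H]1C | intermediate
26 | (E)-vinylstannane | CCCC[Sn](CCCC)(CCCC)/C=C/[C@H](C)[C@H](O)[C@@H](C)[C@@H](O[Si](CC)(CC)CC)[C@@H](C)[C@@H]1O[C@@]2(C)CC[C@H](O2)[C@H]1C | intermediate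
27 | propargyl alcohol | C#CCO | starting material
28 | (Z)-vinylmagnesium bromide alkoxide from carbomagnesiation | C/C(=C/[Mg]Br)CO[Mg]Br | intermediate
29 | (Z)-3-iodo-2-methylprop-2-en-1-ol | C/C(=C/I)CO | intermediate
30 | (Z)-3-iodo-2-methylacrylic acid | C/C(=C/I)C(=O)O | intermediate
31 | diisopropyl squarate | CC(C)OC1=C(OC(C)C)C(=O)C1=O | starting material
32 | 4-hydroxy-2,3-diisopropoxycyclobut-2-en-1-one (racemic) | CC(C)OC1=C(OC(C)C)C(O)C1=O | intermediate
33 | 3-isopropoxycyclobut-3-ene-1,2-dione | CC(C)OC1=CC(=O)C1=O | intermediate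
34 | 2,4-dihydroxy-3-methylbenzoic acid | Cc1c(O)ccc(C(=O)O)c1O | starting material
35 | 2,4-dihydroxy-5-iodo-3-methylbenzoic acid | Cc1c(O)c(I)cc(C(=O)O)c1O | intermediate
36 | 4-methoxybenzyl 5-iodo-2,4-bis[(4-methoxybenzyl)oxy]-3-methylbenzoate | O=C(OCc1ccc(OC)cc1)c1cc(I)c(OCc2ccc(OC)cc2)c(C)c1OCc1ccc(OC)cc1 | intermediate
37 | arylmagnesium chloride from 36 | O=C(OCc1ccc(OC)cc1)c1cc([Mg]Cl)c(OCc2ccc(OC)cc2)c(C)c1OCc1ccc(OC)cc1 | intermediate
38 | 4-aryl-4-hydroxy-3-isopropoxycyclobut-2-en-1-one (racemic carbinol) | CC(C)OC1=CC(=O)C1(O)c1cc(C(=O)OCc2ccc(OC)cc2)c(OCc2ccc(OC)cc2)c(C)c1OCc1ccc(OC)cc1 | intermediate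
39 | 2-isopropoxynaphthalene-1,4-diol with PMB ester and PMB ethers | CC(C)Oc1cc(O)c2c(C(=O)OCc3ccc(OC)cc3)c(OCc3ccc(OC)cc3)c(C)c(OCc3ccc(OC)cc3)c2c1O | intermediate
40 | 4-methoxybenzyl 6-isopropoxy-2,4-bis[(4-methoxybenzyl)oxy]-3-methyl-5,8-dioxo-5,8-dihydronaphthalene-1-carboxylate | CC(C)OC1=CC(=O)c2c(C(=O)OCc3ccc(OC)cc3)c(OCc3ccc(OC)cc3)c(C)c(OCc3ccc(OC)cc3)c2C1=O | intermediate
41 | corresponding 2-aminonaphthoquinone | NC1=CC(=O)c2c(C(=O)OCc3ccc(OC)cc3)c(OCc3ccc(OC)cc3)c(C)c(OCc3ccc(OC)cc3)c2C1=O | intermediate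
42 | (Z)-3-iodo-2-methylacryloyl chloride | C/C(=C/I)C(=O)Cl | intermediate
43 | (Z)-3-iodo-2-methylacrylamide of 41 | C/C(=C/I)C(=O)NC1=CC(=O)c2c(C(=O)OCc3ccc(OC)cc3)c(OCc3ccc(OC)cc3)c(C)c(OCc3ccc(OC)cc3)c2C1=O | intermediate
44 | tris-PMB 9-O-TES rifsaliniketal | C/C(=C/C=C/[C@H](C)[C@H](O)[C@@H](C)[C@@H](O[Si](CC)(CC)CC)[C@@H](C)[C@@H]1O[C@@]2(C)CC[C@H](O2)[C@H]1C)C(=O)NC1=CC(=O)c2c(C(=O)OCc3ccc(OC)cc3)c(OCc3ccc(OC)cc3)c(C)c(OCc3ccc(OC)cc3)c2C1=O | intermediate
45 | rifsaliniketal | C/C(=C/C=C/[C@H](C)[C@H](O)[C@@H](C)[C@@H](O)[C@@H](C)[C@@H]1O[C@@]2(C)CC[C@H](O2)[C@H]1C)C(=O)NC1=CC(=O)c2c(C(=O)O)c(O)c(C)c(O)c2C1=O | target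

Total step count: 27
Longest linear sequence: 17 steps (1–13, 15, 16, 26, 27)

Steps most likely to fail

**Step 6.**
- Risk: the weakly nucleophilic ester carbonyl may lose the race for the carbenoid to dimerisation or C–H insertion. The ylide may also tautomerise by 1,4-H shift from its methyl group before the dipolarophile reaches it.
- Fallback (no carbene chemistry, classical keto-diol ketalisation): the fallback sets out from 1. Evans syn aldol with methacrolein gives the isopropenyl aldol adduct F1, LiBH4 gives the diol F2, and TBSCl/imidazole gives the bis-silyl ether F3. A(1,3)-strain-controlled hydroboration with 9-BBN and NaOH/H2O2 gives the 11,12-anti primary alcohol F4, and Dess–Martin oxidation gives the aldehyde F5. Felkin-selective addition of the Grignard reagent from 2-(2-bromoethyl)-2-methyl-1,3-dioxolane gives the 12,13-syn carbinol F6. Aqueous HCl in THF strips both silyl ethers and the dioxolane, and the released keto triol closes to 15, where the route is rejoined.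

**Step 27.**
- Risk: acid exposure of the complete molecule may cause protodecarboxylation of the salicylic-type acid, Z to E isomerisation of the dienamide, or alkylation of the diene by PMB cations.
- Fallback (deprotect the arene before the union): the fallback sets out from 43 and 26. TFA/anisole on 43 gives the free acid diphenol iodoacrylamide F9. Neutral Stille coupling of F9 with 26 gives 9-O-TES rifsaliniketal F10. Buffered HF·pyridine in THF removes the last silyl group and arrives at 45.

**Step 25.**
- Risk: the vinylogous-amide nitrogen may be too poor a nucleophile, so that O-acylation, hydrolysis of the acid chloride, or base-induced isomerisation of the iodoalkene takes over.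
- Fallback (redox switch of the nucleophile): the fallback sets out from 41. Na2S2O4 in THF–H2O reduces it to the aminonaphthohydroquinone F7. Its aniline-type nitrogen is acylated by 42 with pyridine at −20 °C to give the anilide hydroquinone F8, and Ag2O oxidation returns to 43.

Further compounds
F1 | step 6 | (S)-4-benzyl-3-(3-hydroxy-2,4-dimethylpent-4-enoyl)oxazolidin-2-one, 10,11-syn | O=C([C@@H](C)[C@@H](C(C)=C)O)N1[C@@H](Cc2ccccc2)COC1=O
F2 | step 6 | 2,4-dimethylpent-4-ene-1,3-diol, 10,11-syn | OC[C@@H](C)[C@@H](C(C)=C)O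
F3 | step 6 | bis-TBS ether of F2 | CC(C)(C)[Si](C)(C)OC[C@@H](C)[C@@H](C(C)=C)O[Si](C)(C)C(C)(C)C
F4 | step 6 | C13 primary alcohol, 11,12-anti | CC(C)(C)[Si](C)(C)OC[C@@H](C)[C@@H]([C@H](C)CO)O[Si](C)(C)C(C)(C)C
F5 | step 6 | C13 aldehyde | CC(C)(C)[Si](C)(C)OC[C@@H](C)[C@@H]([C@H](C)C=O)O[Si](C)(C)C(C)(C)C
F6 | step 6 | C13 carbinol with dioxolane-masked C16 ketone, 12,13-syn | CC(C)(C)[Si](C)(C)OC[C@@H](C)[C@@H]([C@H](C)[C@@H](O)CCC1(C)OCCO1)O[Si](C)(C)C(C)(C)C
F7 | step 25 | 2-aminonaphthalene-1,4-diol from 41 | Nc1cc(O)c2c(C(=O)OCc3ccc(OC)cc3)c(OCc3ccc(OC)cc3)c(C)c(OCc3ccc(OC)cc3)c2c1O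
F8 | step 25 | (Z)-3-iodo-2-methylacrylanilide hydroquinone | C/C(=C/I)C(=O)Nc1cc(O)c2c(C(=O)OCc3ccc(OC)cc3)c(OCc3ccc(OC)cc3)c(C)c(OCc3ccc(OC)cc3)c2c1O
F9 | step 27 | deprotected iodoacrylamide naphthoquinone carboxylic acid | C/C(=C/I)C(=O)NC1=CC(=O)c2c(C(=O)O)c(O)c(C)c(O)c2C1=O
F10 | step 27 | 9-O-TES rifsaliniketal | C/C(=C/C=C/[C@H](C)[C@H](O)[C@@H](C)[C@@H](O[Si](CC)(CC)CC)[C@@H](C)[C@@H]1O[C@@]2(C)CC[C@H](O2)[C@H]1C)C(=O)NC1=CC(=O)c2c(C(=O)O)c(O)c(C)c(O)c2C1=O
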